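The route rests on disconnecting the C6–C7 bond, which is shared by the ten-membered carbocycle (C1–C10) and the butenolide (O–C6–C7=C11–C12). C7 is the β-carbon of a (Z)-enoate and C6 a carbinol carbon next to the 4,5-epoxide. A nickel/chromium-mediated (Nozaki–Hiyama–Kishi) addition of a (Z)-β-iodo-α-(silyloxymethyl)acrylate to an α,β-epoxy aldehyde therefore closes the macrocycle, sets C6 and, by lactonisation of the cis-disposed alkoxide and ester, forms the butenolide in the same operation. The acyclic precursor is assembled linearly from geranyl acetate by crotylation, propiolate alkynylation, iodide/formaldehyde halo-aldol and late Sharpless epoxidation.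

Key step: step 12

Remark on the chemistry: positions follow germacrane numbering (ring C1–C10; C11, C12, C13 = α-carbon, carbonyl carbon and CH2OH carbon of the lactone). The (Z)-crotylborane of the (+)-Ipc2BOMe series and (R,R)-ProPhenol are assumed to be the enantiomers that attack the Re face of their aldehydes.

Step 1
Reactants: 1 geranyl acetate
Product: 3 (2E)-3-methyl-6-oxohex-2-en-1-yl acetate, via ozonide 2 (not isolated)
Conditions: O3 (1.0 equiv), CH2Cl2, −78 °C; then Me2S, −78 °C → rt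
Reagents that add atoms: ozone, [O-][O+]=O
Why: The remote trisubstituted alkene is more electron-rich than the 2,3-alkene deactivated by the allylic acetate, so one equivalent of ozone should cleave it selectively (ozonolysis with reductive work-up); no stereocentre is formed.

Step 2
Reactants: 3 (2E)-3-methyl-6-oxohex-2-en-1-yl acetate
Product: 5 (2E,6S,7S)-6-hydroxy-3,7-dimethylnona-2,8-dien-1-yl acetate, via borinate ester 4 (not isolated)
Conditions: (Z)-crotyl-B(Ipc)2 [from cis-2-butene, n-BuLi, KOtBu, (+)-Ipc2BOMe, BF3·OEt2], THF/Et2O, −78 °C; then ethanolamine, rt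
Reagents that add atoms: (Z)-crotyldiisopinocampheylborane, C/C=C\CB([C@H]1C[C@H]2C[C@@H]([C@@H]1C)C2(C)C)[C@H]1C[C@H]2C[C@@H]([C@@H]1C)C2(C)C
Why: Brown asymmetric crotylboration through a chair transition state: the (Z)-crotyl geometry gives the syn C1-OH/C10-Me relationship and the isopinocampheyl groups direct Re-face attack, setting 1S and 10S (germacrane numbering).

Step 3
Reactants: 5 (2E,6S,7S)-6-hydroxy-3,7-dimethylnona-2,8-dien-1-yl acetate
Product: 6 (2E,6S,7S)-3,7-dimethylnona-2,8-diene-1,6-diyl diacetate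
Conditions: Ac2O, pyridine, DMAP (cat.), CH2Cl2, rt
Reagents that add atoms: acetic anhydride, CC(=O)OC(C)=O
Why: DMAP-catalysed acylation installs the C1 acetate of the target with retention at the carbinol carbon.

Step 4
Reactants: 6 (2E,6S,7S)-3,7-dimethylnona-2,8-diene-1,6-diyl diacetate
Product: 8 (2E,6S,7S)-9-hydroxy-3,7-dimethylnon-2-ene-1,6-diyl diacetate, via alkylborane 7 (not isolated)
Conditions: 9-BBN, THF, 0 °C → rt; then 30% H2O2, aq. NaOAc, rt
Reagents that add atoms: hydrogen peroxide, OO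
Why: Anti-Markovnikov hydroboration–oxidation; 9-BBN discriminates the terminal vinyl group from the trisubstituted alkene and the buffered oxidation should spare both acetates.

Step 5
Reactants: 8 (2E,6S,7S)-9-hydroxy-3,7-dimethylnon-2-ene-1,6-diyl diacetate
Product: 9 (2E,6S,7S)-3,7-dimethyl-9-oxonon-2-ene-1,6-diyl diacetate
Conditions: Dess–Martin periodinane, NaHCO3, CH2Cl2, rt
Reagents that add atoms: none
Why: Dess–Martin oxidation of the primary alcohol under buffered, non-epimerising conditions gives the C8 aldehyde.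

Step 6
Reactants: 9 (2E,6S,7S)-3,7-dimethyl-9-oxonon-2-ene-1,6-diyl diacetate; 10 methyl propiolate
Product: 11 methyl (4S,6S,7S,10E)-7,12-diacetoxy-4-hydroxy-6,10-dimethyldodec-10-en-2-ynoate
Conditions: (R,R)-ProPhenol (20 mol %), Me2Zn, Ph3PO (40 mol %), toluene, 4 °C
Reagents that add atoms: none
Why: Trost asymmetric alkynylation: the zinc alkynylide is delivered to the Re face of the aldehyde inside the dinuclear zinc–ProPhenol pocket, setting 8S under catalyst control.

Step 7
Reactants: 11 methyl (4S,6S,7S,10E)-7,12-diacetoxy-4-hydroxy-6,10-dimethyldodec-10-en-2-ynoate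
Product: 13 methyl (2Z,4S,6S,7S,10E)-7,12-diacetoxy-4-hydroxy-2-(hydroxymethyl)-3-iodo-6,10-dimethyldodeca-2,10-dienoate, via magnesium allenolate 12 (not isolated)
Conditions: MgI2, HCHO (monomer, THF solution), CH2Cl2, −20 → 0 °C
Reagents that add atoms: magnesium diiodide, [Mg+2].[I-].[I-]; formaldehyde, C=O
Why: Halo-aldol (β-iodo Morita–Baylis–Hillman) reaction: iodide adds to the β-carbon C7 and the allenolate is hydroxymethylated at C11 on the side away from iodine, so iodine and ester should end up cis (Z), the anti-addition sense known from hydroiodination of 2-alkynoates; no stereocentre is formed.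

Step 8
Reactants: 13 methyl (2Z,4S,6S,7S,10E)-7,12-diacetoxy-4-hydroxy-2-(hydroxymethyl)-3-iodo-6,10-dimethyldodeca-2,10-dienoate
Product: 14 methyl (2Z,4S,6S,7S,10E)-7,12-diacetoxy-2-{[(tert-butyldimethylsilyl)oxy]methyl}-4-hydroxy-3-iodo-6,10-dimethyldodeca-2,10-dienoate
Conditions: TBSCl, imidazole, CH2Cl2, 0 °C
Reagents that add atoms: tert-butyldimethylsilyl chloride, CC(C)(C)[Si](C)(C)Cl
Why: Silylation selective for the primary allylic C13 hydroxyl over the hindered secondary C8 hydroxyl next to the tetrasubstituted alkene.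

Step 9
Reactants: 14 methyl (2Z,4S,6S,7S,10E)-7,12-diacetoxy-2-{[(tert-butyldimethylsilyl)oxy]methyl}-4-hydroxy-3-iodo-6,10-dimethyldodeca-2,10-dienoate
Product: 15 methyl (2Z,4S,6S,7S,10E)-7-acetoxy-2-{[(tert-butyldimethylsilyl)oxy]methyl}-4,12-dihydroxy-3-iodo-6,10-dimethyldodeca-2,10-dienoate
Conditions: Novozym 435 (immobilised Candida antarctica lipase B), pH 7 phosphate buffer/acetone, 30 °C
Reagents that add atoms: none
Why: Lipase-catalysed regioselective ester hydrolysis: the unhindered primary allylic acetate is accepted while the secondary C1 acetate flanked by the C10 methyl branch is not, and neutral pH spares the β-iodo enoate.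

Step 10
Reactants: 15 methyl (2Z,4S,6S,7S,10E)-7-acetoxy-2-{[(tert-butyldimethylsilyl)oxy]methyl}-4,12-dihydroxy-3-iodo-6,10-dimethyldodeca-2,10-dienoate
Product: 16 methyl (2Z,4S,6S,7S)-7-acetoxy-2-{[(tert-butyldimethylsilyl)oxy]methyl}-4-hydroxy-9-[(2R,3R)-3-(hydroxymethyl)-2-methyloxiran-2-yl]-3-iodo-6-methylnon-2-enoate
Conditions: Ti(OiPr)4 (30 mol %), D-(−)-DET (36 mol %), t-BuOOH, 4 Å MS, CH2Cl2, −20 °C
Reagents that add atoms: tert-butyl hydroperoxide, CC(C)(C)OO
Why: Sharpless asymmetric epoxidation: D-(−)-tartrate delivers oxygen to the face of the (E)-allylic alcohol that gives the 4R,5R epoxide under reagent control, and the electron-poor iodo-enoate alkene is inert.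

Step 11
Reactants: 16 methyl (2Z,4S,6S,7S)-7-acetoxy-2-{[(tert-butyldimethylsilyl)oxy]methyl}-4-hydroxy-9-[(2R,3R)-3-(hydroxymethyl)-2-methyloxiran-2-yl]-3-iodo-6-methylnon-2-enoate
Product: 17 methyl (2Z,4S,6S,7S)-7-acetoxy-2-{[(tert-butyldimethylsilyl)oxy]methyl}-9-[(2R,3S)-3-formyl-2-methyloxiran-2-yl]-4-hydroxy-3-iodo-6-methylnon-2-enoate
Conditions: TEMPO (10 mol %), PhI(OAc)2, CH2Cl2, rt
Reagents that add atoms: none
Why: Oxoammonium (TEMPO/PhI(OAc)2) oxidation is selective for the primary epoxy alcohol over the hindered secondary C8 carbinol and gives the non-epimerisable epoxy aldehyde (the CIP label at the formyl-bearing carbon changes, the geometry does not).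

Step 12
Reactants: 17 methyl (2Z,4S,6S,7S)-7-acetoxy-2-{[(tert-butyldimethylsilyl)oxy]methyl}-9-[(2R,3S)-3-formyl-2-methyloxiran-2-yl]-4-hydroxy-3-iodo-6-methylnon-2-enoate
Product: 20 (1S,4R,5R,6S,8S,10S)-1-acetoxy-13-(tert-butyldimethylsilyloxy)-4,5-epoxy-8-hydroxygermacr-7(11)-en-12,6-olide, via alkenylchromium species 18 (not isolated), via seco hydroxy ester 19 (not isolated)
Conditions: CrCl2 (15 equiv), NiCl2 (2 mol % of the CrCl2), DMSO/THF, rt, slow addition to 2 mM; aq. NH4Cl work-up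
Reagents that add atoms: none
Why: Zerovalent nickel inserts into the C7–I bond, the alkenyl group is passed to trivalent chromium, and alkenylchromium 18 adds to the C6 aldehyde; the chromium alkoxide of 19, held cis to the ester by the (Z)-alkene, then attacks C12 and expels methoxide. The closest known reactions are the Nozaki–Hiyama–Kishi closure of medium rings and the NHK/lactonisation of (Z)-β-iodoacrylates with aldehydes to butenolides. The cyclodecane closes by a 10-exo-trig 1,2-addition and the butenolide by a 5-exo-trig acyl substitution. The one new stereocentre, C6, is controlled by the epoxide: C7 attacks anti to the C5–O bond (Cornforth/polar Felkin–Anh), and the C4 methyl, cis to the formyl group, keeps the chromium-bound carbonyl oxygen turned away from C4, which exposes the face leading to 6S with H5 and H6 anti. The step needs ring closure over oligomerisation (high dilution), retention of the alkene geometry (configurationally stable alkenyl–nickel and –chromium species) and chemoselectivity for the aldehyde over esters, epoxide and the free C8 hydroxyl, which is the usual behaviour of organochromium reagents.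

Step 13
Reactants: 20 (1S,4R,5R,6S,8S,10S)-1-acetoxy-13-(tert-butyldimethylsilyloxy)-4,5-epoxy-8-hydroxygermacr-7(11)-en-12,6-olide
Product: 21 13-O-(tert-butyldimethylsilyl)glaucolide L (8-O-methacryloyl derivative of 20)
Conditions: methacrylic anhydride, Et3N, DMAP (cat.), CH2Cl2, 0 °C → rt
Reagents that add atoms: methacrylic anhydride, C=C(C)C(=O)OC(=O)C(C)=C
Why: DMAP-catalysed acylation of the only free hydroxyl (C8) with retention; the mild base should not touch the epoxide or the butenolide.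

Step 14
Reactants: 21 13-O-(tert-butyldimethylsilyl)glaucolide L
Product: 22 glaucolide L
Conditions: HF·pyridine, pyridine, THF, 0 °C
Reagents that add atoms: none
Why: Buffered fluoride cleavage of the primary allylic silyl ether releases the C13 hydroxyl without acyl migration or epoxide opening; no stereocentre is affected.

Compound list
1 | geranyl acetate, (2E)-3,7-dimethylocta-2,6-dien-1-yl acetate | CC(C)=CCC/C(C)=C/COC(C)=O | starting material
2 | ozonide, (2E)-5-(5,5-dimethyl-1,2,4-trioxolan-3-yl)-3-methylpent-2-en-1-yl acetate | CC1(C)OOC(CC/C(C)=C/COC(C)=O)O1 | intermediate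
3 | (2E)-3-methyl-6-oxohex-2-en-1-yl acetate | O=CCC/C(C)=C/COC(C)=O | intermediate
4 | diisopinocampheylborinate ester of 5 (O–B(Ipc)2 on the C6 oxygen) | C=C[C@H](C)[C@@H](OB([C@H]1C[C@H]2C[C@@H]([C@@H]1C)C2(C)C)[C@H]1C[C@H]2C[C@@H]([C@@H]1C)C2(C)C)CC/C(C)=C/COC(C)=O | intermediate
5 | (2E,6S,7S)-6-hydroxy-3,7-dimethylnona-2,8-dien-1-yl acetate | C=C[C@H](C)[C@@H](O)CC/C(C)=C/COC(C)=O | intermediate
6 | (2E,6S,7S)-3,7-dimethylnona-2,8-diene-1,6-diyl diacetate | C=C[C@H](C)[C@@H](OC(C)=O)CC/C(C)=C/COC(C)=O | intermediate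
7 | B-alkyl-9-borabicyclo[3.3.1]nonane from 6 (boron on the terminal carbon C9) | C(C[C@H](C)[C@@H](OC(C)=O)CC/C(C)=C/COC(C)=O)B1C2CCCC1CCC2 | intermediate
8 | (2E,6S,7S)-9-hydroxy-3,7-dimethylnon-2-ene-1,6-diyl diacetate | OCC[C@H](C)[C@@H](OC(C)=O)CC/C(C)=C/COC(C)=O | intermediate
9 | (2E,6S,7S)-3,7-dimethyl-9-oxonon-2-ene-1,6-diyl diacetate | O=CC[C@H](C)[C@@H](OC(C)=O)CC/C(C)=C/COC(C)=O | intermediate
10 | methyl propiolate | COC(=O)C#C | starting material
11 | methyl (4S,6S,7S,10E)-7,12-diacetoxy-4-hydroxy-6,10-dimethyldodec-10-en-2-ynoate | COC(=O)C#C[C@@H](O)C[C@H](C)[C@@H](OC(C)=O)CC/C(C)=C/COC(C)=O | intermediate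
12 | magnesium β-iodo allenolate of 11 (iodine on C3, O–MgI ketene acetal) | COC(O[Mg]I)=C=C(I)[C@@H](O)C[C@H](C)[C@@H](OC(C)=O)CC/C(C)=C/COC(C)=O | intermediate
13 | methyl (2Z,4S,6S,7S,10E)-7,12-diacetoxy-4-hydroxy-2-(hydroxymethyl)-3-iodo-6,10-dimethyldodeca-2,10-dienoate | COC(=O)/C(CO)=C(\I)[C@@H](O)C[C@H](C)[C@@H](OC(C)=O)CC/C(C)=C/COC(C)=O | intermediate
14 | methyl (2Z,4S,6S,7S,10E)-7,12-diacetoxy-2-{[(tert-butyldimethylsilyl)oxy]methyl}-4-hydroxy-3-iodo-6,10-dimethyldodeca-2,10-dienoate | COC(=O)/C(CO[Si](C)(C)C(C)(C)C)=C(\I)[C@@H](O)C[C@H](C)[C@@H](OC(C)=O)CC/C(C)=C/COC(C)=O | intermediate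
15 | methyl (2Z,4S,6S,7S,10E)-7-acetoxy-2-{[(tert-butyldimethylsilyl)oxy]methyl}-4,12-dihydroxy-3-iodo-6,10-dimethyldodeca-2,10-dienoate | COC(=O)/C(CO[Si](C)(C)C(C)(C)C)=C(\I)[C@@H](O)C[C@H](C)[C@@H](OC(C)=O)CC/C(C)=C/CO | intermediate
16 | methyl (2Z,4S,6S,7S)-7-acetoxy-2-{[(tert-butyldimethylsilyl)oxy]methyl}-4-hydroxy-9-[(2R,3R)-3-(hydroxymethyl)-2-methyloxiran-2-yl]-3-iodo-6-methylnon-2-enoate | COC(=O)/C(CO[Si](C)(C)C(C)(C)C)=C(\I)[C@@H](O)C[C@H](C)[C@@H](OC(C)=O)CC[C@@]1(C)O[C@@H]1CO | intermediate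
17 | methyl (2Z,4S,6S,7S)-7-acetoxy-2-{[(tert-butyldimethylsilyl)oxy]methyl}-9-[(2R,3S)-3-formyl-2-methyloxiran-2-yl]-4-hydroxy-3-iodo-6-methylnon-2-enoate | COC(=O)/C(CO[Si](C)(C)C(C)(C)C)=C(\I)[C@@H](O)C[C@H](C)[C@@H](OC(C)=O)CC[C@@]1(C)O[C@@H]1C=O | intermediate
18 | alkenylchromium dichloride derived from 17 (CrCl2 in place of iodine) | COC(=O)/C(CO[Si](C)(C)C(C)(C)C)=C(\[Cr](Cl)Cl)[C@@H](O)C[C@H](C)[C@@H](OC(C)=O)CC[C@@]1(C)O[C@@H]1C=O | intermediate
19 | seco hydroxy ester (ten-membered ring closed, 6S-hydroxyl free, exocyclic (Z)-alkylidene methyl ester not yet lactonised; formed as its chromium alkoxide) | O[C@H]1C[C@H](C)[C@@H](OC(C)=O)CC[C@@]2(C)O[C@@H]2[C@@H](O)/C1=C(/CO[Si](C)(C)C(C)(C)C)C(=O)OC | intermediate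
20 | (1S,4R,5R,6S,8S,10S)-1-acetoxy-13-(tert-butyldimethylsilyloxy)-4,5-epoxy-8-hydroxygermacr-7(11)-en-12,6-olide | O[C@H]1C[C@H](C)[C@@H](OC(C)=O)CC[C@@]2(C)O[C@@H]2[C@H]2OC(=O)C(CO[Si](C)(C)C(C)(C)C)=C12 | intermediate
21 | 13-O-(tert-butyldimethylsilyl)glaucolide L | C=C(C)C(=O)O[C@H]1C[C@H](C)[C@@H](OC(C)=O)CC[C@@]2(C)O[C@@H]2[C@H]2OC(=O)C(CO[Si](C)(C)C(C)(C)C)=C12 | intermediate
22 | glaucolide L | C=C(C)C(=O)O[C@H]1C[C@H](C)[C@@H](OC(C)=O)CC[C@@]2(C)O[C@@H]2[C@H]2OC(=O)C(CO)=C12 | target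

Total step count: 14. Longest linear sequence: 14 steps (from geranyl acetate 1).

Steps most likely to fail

Step 12 (key step). The chromium salts may open or reduce the epoxy aldehyde, intermolecular coupling may outpace the slow closure at the hindered tetrasubstituted alkenyl carbon, or the aldehyde may be attacked on the undesired face. The fallback introduces the epoxide after ring closure. Setting out from 15, the allylic alcohol is oxidised with MnO2 (CH2Cl2, rt; the hindered, electron-poor C8 carbinol should be spared) to the (E)-enal F1. The same nickel/chromium closure (CrCl2, NiCl2, DMSO, high dilution) on this more robust enal should give the 4,5-(E)-unsaturated macrocyclic butenolide F2. mCPBA (NaHCO3, CH2Cl2, 0 °C) should then epoxidise the only electron-rich alkene from its peripheral face, as in the epoxidation of germacrolides, and the route is rejoined at 20.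

Step 7. Iodide addition to the internal ynoate may be slow, and reversible iodide addition may erode the alkene geometry, the wrong isomer then being drained by lactonisation onto the C8 hydroxyl. The fallback fixes the geometry through a chelated enolate instead of an allenolate. Setting out from 11, silylation (Et3SiOTf, 2,6-lutidine) gives the triethylsilyl ether F3. Pyrrolidine addition followed by mild aqueous acid hydrolysis of the enamine gives the β-keto ester F4. Hydroxymethylation (aq. HCHO, KHCO3) gives the hydroxymethyl keto ester F5, and TBSCl/imidazole gives its silyl ether F6. NaH followed by Tf2O traps the chelated sodium enolate as the (Z)-enol triflate F7. Nickel-catalysed triflate–iodide exchange (Ni(cod)2, NaI, DMA/THF) gives the vinyl iodide F8, and selective removal of the triethylsilyl group (PPTS, MeOH, 0 °C) rejoins the route at 14.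

Step 6. Enolisation and self-aldol condensation of the α-unbranched aldehyde, and incomplete catalyst control at C8, may lower yield and diastereomeric purity. Setting out from 9 and 10, lithiated methyl propiolate (LiN(SiMe3)2, THF, −78 °C) adds without stereocontrol to give the C8-epimeric propargylic alcohols F9. Dess–Martin oxidation gives the ynone F10, and Midland reduction with (S)-Alpine-Borane should return 11 as a single C8 epimer.

Further compounds
F1 | step 12 | methyl (2Z,4S,6S,7S,10E)-7-acetoxy-2-{[(tert-butyldimethylsilyl)oxy]methyl}-4-hydroxy-3-iodo-6,10-dimethyl-12-oxododeca-2,10-dienoate | COC(=O)/C(CO[Si](C)(C)C(C)(C)C)=C(\I)[C@@H](O)C[C@H](C)[C@@H](OC(C)=O)CC/C(C)=C/C=O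
F2 | step 12 | 4,5-(E)-alkene analogue of 20 (1-acetoxy-13-(tert-butyldimethylsilyloxy)-8-hydroxygermacra-4E,7(11)-dien-12,6-olide, same spatial arrangement at C1, C6, C8, C10) | O[C@H]1C[C@H](C)[C@@H](OC(C)=O)CC/C(C)=C/[C@H]2OC(=O)C(CO[Si](C)(C)C(C)(C)C)=C12
F3 | step 7 | methyl (4S,6S,7S,10E)-7,12-diacetoxy-6,10-dimethyl-4-(triethylsilyloxy)dodec-10-en-2-ynoate | COC(=O)C#C[C@@H](O[Si](CC)(CC)CC)C[C@H](C)[C@@H](OC(C)=O)CC/C(C)=C/COC(C)=O
F4 | step 7 | methyl (4S,6S,7S,10E)-7,12-diacetoxy-6,10-dimethyl-3-oxo-4-(triethylsilyloxy)dodec-10-enoate | COC(=O)CC(=O)[C@@H](O[Si](CC)(CC)CC)C[C@H](C)[C@@H](OC(C)=O)CC/C(C)=C/COC(C)=O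
F5 | step 7 | methyl (4S,6S,7S,10E)-7,12-diacetoxy-2-(hydroxymethyl)-6,10-dimethyl-3-oxo-4-(triethylsilyloxy)dodec-10-enoate (C2 epimers) | COC(=O)C(CO)C(=O)[C@@H](O[Si](CC)(CC)CC)C[C@H](C)[C@@H](OC(C)=O)CC/C(C)=C/COC(C)=O
F6 | step 7 | methyl (4S,6S,7S,10E)-7,12-diacetoxy-2-{[(tert-butyldimethylsilyl)oxy]methyl}-6,10-dimethyl-3-oxo-4-(triethylsilyloxy)dodec-10-enoate (C2 epimers) | COC(=O)C(CO[Si](C)(C)C(C)(C)C)C(=O)[C@@H](O[Si](CC)(CC)CC)C[C@H](C)[C@@H](OC(C)=O)CC/C(C)=C/COC(C)=O
F7 | step 7 | methyl (2Z,4S,6S,7S,10E)-7,12-diacetoxy-2-{[(tert-butyldimethylsilyl)oxy]methyl}-6,10-dimethyl-4-(triethylsilyloxy)-3-(trifluoromethylsulfonyloxy)dodeca-2,10-dienoate | COC(=O)/C(CO[Si](C)(C)C(C)(C)C)=C(\OS(=O)(=O)C(F)(F)F)[C@@H](O[Si](CC)(CC)CC)C[C@H](C)[C@@H](OC(C)=O)CC/C(C)=C/COC(C)=O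
F8 | step 7 | methyl (2Z,4S,6S,7S,10E)-7,12-diacetoxy-2-{[(tert-butyldimethylsilyl)oxy]methyl}-3-iodo-6,10-dimethyl-4-(triethylsilyloxy)dodeca-2,10-dienoate | COC(=O)/C(CO[Si](C)(C)C(C)(C)C)=C(\I)[C@@H](O[Si](CC)(CC)CC)C[C@H](C)[C@@H](OC(C)=O)CC/C(C)=C/COC(C)=O
F9 | step 6 | methyl (6S,7S,10E)-7,12-diacetoxy-4-hydroxy-6,10-dimethyldodec-10-en-2-ynoate (mixture of C4 epimers) | COC(=O)C#CC(O)C[C@H](C)[C@@H](OC(C)=O)CC/C(C)=C/COC(C)=O
F10 | step 6 | methyl (6S,7S,10E)-7,12-diacetoxy-6,10-dimethyl-4-oxododec-10-en-2-ynoate | COC(=O)C#CC(=O)C[C@H](C)[C@@H](OC(C)=O)CC/C(C)=C/COC(C)=O
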